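**Assumption (one line):** pinostilbene and resveratrol triacetate are taken as catalog compounds, and the sense of induction of the phosphoric acid is unproven, so which enantiomer gives the (1R,5S,6R,7R) series is to be established on the first run.

## Retrosynthetic overview

1. The target (6) ⇐ near-neutral removal of three aryl acetates from triacetate 5.
2. 5 ⇐ one oxidative dearomative (3+2) annulation of two differently masked stilbenes: the resorcinol ring of 4 reacts twice as a carbon nucleophile, and the 2e-oxidised 4-hydroxystilbene 2 supplies C6 then C7 as a 1,2-dielectrophile.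
3. Ring order: the six-membered ring is the dearomatised arene of 4; the five-membered ring closes in the same step (C5–C6 first, then C1–C7), which creates the bicyclo[3.2.1]octenedione and all four stereocenters.
4. Role assignment: in 4 the 4′-OAc blocks oxidation and the O-methyl removes the phenolic OH that would otherwise close to a dihydrobenzofuran (it is lost as methanol); 2 carries the only oxidisable phenol.
5. 2 and 4 ⇐ lipase-controlled regioselective de-acetylation / acetylation of resveratrol triacetate (1) and pinostilbene (3).

Bicycle numbering used below: C1 and C5 bridgeheads, C2 enone C=O, C3=C4, C6/C7 two-carbon bridge, C8 bridging C=O.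

## Route

**Step 1**
Reactants: 1, resveratrol triacetate, (E)-3,5,4′-triacetoxystilbene
Product: 2, (E)-3,5-diacetoxy-4′-hydroxystilbene (3,5-di-O-acetylresveratrol)
Conditions: immobilised Candida antarctica lipase B, n-BuOH (4 equiv), MTBE, 40 °C
Reagents that add atoms: none
Why: Lipase-catalysed regioselective alcoholysis (transesterification) removes only the unhindered 4′-acetate and leaves the 3,5-diacetate; no stereocenter.

**Step 2**
Reactants: 3, pinostilbene, (E)-3,4′-dihydroxy-5-methoxystilbene
Product: 4, (E)-4′-acetoxy-3-hydroxy-5-methoxystilbene (4′-O-acetylpinostilbene)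
Conditions: Burkholderia cepacia lipase (lipase PS), vinyl acetate (5 equiv), t-AmOH, 40 °C
Reagents that add atoms: vinyl acetate, C=COC(C)=O (acetyl group)
Why: Lipase-catalysed regioselective O-acylation of the unhindered 4′-OH, as established for resveratrol, leaves the resorcinol-type OH free; no stereocenter.

**Step 3 (key step)**
Reactants: 4, (E)-4′-acetoxy-3-hydroxy-5-methoxystilbene (3.0 equiv, excess recovered); 2, (E)-3,5-diacetoxy-4′-hydroxystilbene (1.0 equiv)
Product: 5, (1R,5S,6R,7R)-4-[(E)-2-(4-acetoxyphenyl)ethenyl]-6-(3,5-diacetoxyphenyl)-7-(4-hydroxyphenyl)bicyclo[3.2.1]oct-3-ene-2,8-dione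
Conditions: the appropriate enantiomer of TRIP [3,3′-bis(2,4,6-triisopropylphenyl)-BINOL hydrogen phosphate] (10 mol %), CH2Cl2/PhMe 1:1, −40 °C; 2 and DDQ (1.05 equiv) co-added by syringe pump over 4 h; then aq. NaHCO3/ascorbate
Reagents that add atoms: none obligatory (DDQ only removes 2 H; the O-methyl leaves as MeOH or as the methyl ether of reduced DDQ). If the methyl oxocarbenium survives to work-up, water (O) supplies the carbonyl oxygen.
Why: Proposed new method: a chiral-phosphate-paired oxidative dearomative (3+2) annulation. DDQ takes two electrons from the only free 4-hydroxystilbene phenol (2) to give a quinone-methide cation ion-paired with the chiral phosphate. The ring carbon of 4 ortho to its OH (which is hydrogen-bonded to the phosphate, while the phosphate also holds the quinone-methide oxygen) attacks cationic C6, which fixes C5 and C6 with the diacetoxyphenyl endo. The resulting non-aromatic dienone has no OH next to C5 (the other oxygen is methylated), so its enol-ether carbon C1 closes on the p-quinone methide C7 (aryl exo, trans to the C6 aryl) faster than keto–phenol tautomerisation, which fixes C1 and C7. The O-methyl oxocarbenium then collapses to the C2 ketone. The closest known reaction types are Büchi-type cationic (5+2)/(3+2) cycloadditions of quinone-monoketal cations with aryl propenes, oxidative phenol/hydroxystilbene couplings that give dihydrobenzofurans, and chiral phosphoric acid control of additions to p-quinone methides.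

**Step 4**
Reactants: 5, tri-O-acetate of the target
Product: 6, (1R,5S,6R,7R)-6-(3,5-dihydroxyphenyl)-7-(4-hydroxyphenyl)-4-[(E)-2-(4-hydroxyphenyl)ethenyl]bicyclo[3.2.1]oct-3-ene-2,8-dione
Conditions: NH4OAc (10 equiv), MeOH/H2O 4:1, rt
Reagents that add atoms: none
Why: Near-neutral methanolysis of aryl acetates unmasks the three phenols without opening the non-enolisable β-diketone (retro-Claisen) or ionising the p-hydroxybenzylic C1–C7 bond; no stereocenter is epimerisable (two bridgeheads, two non-acidic benzylic CH).

## Compound list

1 | resveratrol triacetate, (E)-3,5,4′-triacetoxystilbene | CC(=O)Oc1ccc(/C=C/c2cc(OC(C)=O)cc(OC(C)=O)c2)cc1 | starting material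
2 | (E)-3,5-diacetoxy-4′-hydroxystilbene | CC(=O)Oc1cc(/C=C/c2ccc(O)cc2)cc(OC(C)=O)c1 | intermediate
3 | pinostilbene, (E)-3,4′-dihydroxy-5-methoxystilbene | COc1cc(O)cc(/C=C/c2ccc(O)cc2)c1 | starting material
4 | (E)-4′-acetoxy-3-hydroxy-5-methoxystilbene | COc1cc(O)cc(/C=C/c2ccc(OC(C)=O)cc2)c1 | intermediate
5 | tri-O-acetate of the target, (1R,5S,6R,7R) | O=C1C=C(/C=C/c2ccc(OC(C)=O)cc2)[C@H]2C(=O)[C@@H]1[C@H](c1ccc(O)cc1)[C@H]2c1cc(OC(C)=O)cc(OC(C)=O)c1 | intermediate
6 | (1R,5S,6R,7R)-6-(3,5-dihydroxyphenyl)-7-(4-hydroxyphenyl)-4-[(E)-2-(4-hydroxyphenyl)ethenyl]bicyclo[3.2.1]oct-3-ene-2,8-dione | O=C1C=C(/C=C/c2ccc(O)cc2)[C@H]2C(=O)[C@@H]1[C@H](c1ccc(O)cc1)[C@H]2c1cc(O)cc(O)c1 | target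

## Summary

Total steps: 4. Longest linear sequence: 3 (1 → 2 → 5 → 6, or 3 → 4 → 5 → 6).

Three steps most likely to fail:

1. **Step 3 (proposed new annulation).** Risks: homo-coupling of 2; attack of 4 through the carbon between its two oxygens; rearomatisation before the C1–C7 closure (open-chain or dihydrobenzofuran products); wrong endo/exo sense; low ee. Fallback with known chemistry and a different bond order:
   - chiral-triazolium NHC homoenolate conjugate addition of 4-(silyloxy)cinnamaldehyde to (1E,4E)-1-[3,5-bis(silyloxy)phenyl]-5-[4-(silyloxy)phenyl]penta-1,4-dien-3-one with MeOH trapping (sets C6/C7);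
   - Dieckmann closure to the 2-cinnamoyl-3,4-diarylcyclopentanone;
   - γ-acetylation of its dianion;
   - acid-mediated intramolecular aldol condensation to the bicyclic enedione, then desilylation.
2. **Step 4 (deacetylation).** Risk: retro-Claisen opening or phenoxide-driven C1–C7 cleavage. Fallback: change the protecting-group strategy to TBS ethers on both partners (made by Heck coupling of the silylated halides and styrenes) and finish with HF·pyridine in THF.
3. **Step 2 (regioselective acetylation of pinostilbene).** Risk: over- or mis-acylation on this untested substrate. Fallback: build 4 by C–C coupling instead, Mizoroki–Heck reaction of 3-bromo-5-methoxyphenol with 4-acetoxystyrene (Pd(OAc)2, P(o-tol)3, Et3N, DMF).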